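The route rests on cutting the C3a–C3 bond, the aryl–C(sp2) bond by which ring A carries the exocyclic trisubstituted styrene of the indane. One intramolecular Mizoroki–Heck reaction makes this bond, closes the five-membered carbocycle and, through syn-carbopalladation and syn-β-hydride elimination on an E-alkene, shifts the double bond to the exocyclic C3=CH position with ring A trans to the dihydrobenzofuran aryl. The precursor is a ring A bromoarene bearing the preset anti C1/C2 diaryl stereodiad (relayed through a dihydrocoumarin built on the C7 oxygen) and an E-styryl arm that ends in the trans-2,3-diaryldihydrobenzofuran; the two halves are made separately under catalyst control and joined by Suzuki coupling.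

Key step: step 17

Remark (numbering): the indane is numbered C1 (carries the 4-oxygenated phenyl), C2, C3 (alkylidene carbon), C3a, C4–C7, C7a, with oxygen on C5 and C7; the dihydrobenzofuran is numbered O1, C2, C3, C3a, C4–C7, C7a.
Remark (composition): the target has eight phenolic hydroxyl groups and one ring ether oxygen, so its fully protected precursor is an octa-O-methyl ether.
Assumption (sense of induction): the antipodes of HyperBTM (step 4) and of Rh2(PTAD)4 (step 13; PTAD = N-phthaloyl-(1-adamantyl)glycinate) written below are taken to give the configurations drawn; both antipodes of each catalyst are available, so the one that delivers the drawn configuration is used.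
Assumption (step 4): the kinetic adduct is taken to be mainly the cis-lactone; if the trans-lactone forms directly, the DBU treatment is merely redundant.

Step 1
Reactants: 1 2-bromo-4,6-dimethoxybenzaldehyde
Product: 2 2-bromo-6-hydroxy-4-methoxybenzaldehyde
Conditions: BCl3 (1.2 equiv), CH2Cl2, −78 °C to 0 °C; aqueous work-up
Reagents that add atoms: none
Why: Boron chelates between the formyl oxygen and the neighbouring methoxy group, so this regioselective Lewis-acid ether cleavage should remove only the methyl group ortho to the aldehyde and leave the para methoxy group and the bromide untouched.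

Step 2
Reactants: 2 2-bromo-6-hydroxy-4-methoxybenzaldehyde; 3 4-bromoanisole
Product: 5 racemic (2-bromo-6-hydroxy-4-methoxyphenyl)(4-methoxyphenyl)methanol, via 4-methoxyphenylmagnesium bromide 4 (not isolated)
Conditions: 3, Mg, THF, reflux; then 2 (4 in 2.5-fold excess), THF, 0 °C to rt; sat. NH4Cl
Reagents that add atoms: none
Why: In this Grignard addition the first equivalent of 4 only deprotonates the phenol and a further equivalent adds to the aldehyde, which the adjacent bromine and phenoxide slow but do not block; the carbinol centre is formed racemic on purpose because it becomes planar again in step 4.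

Step 3
Reactants: 5 racemic (2-bromo-6-hydroxy-4-methoxyphenyl)(4-methoxyphenyl)methanol
Product: 6 racemic 3-bromo-5-methoxy-2-[(4-methoxyphenyl)(4-methylbenzenesulfonyl)methyl]phenol
Conditions: p-TolSO2Na (2 equiv), HCO2H/H2O, CH2Cl2, rt
Reagents that add atoms: sodium p-toluenesulfinate, Cc1ccc(S(=O)[O-])cc1.[Na+]
Why: Acid ionises the doubly donor-stabilised benzhydrol (SN1-type substitution by way of the ortho-quinone methide or its protonated form) and the soft sulfinate captures the cation at sulfur, giving a storable sulfone from which mild base regenerates the ortho-quinone methide.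

Step 4
Reactants: 6 racemic 3-bromo-5-methoxy-2-[(4-methoxyphenyl)(4-methylbenzenesulfonyl)methyl]phenol; 7 3,5-dimethoxyphenylacetic acid
Product: 11 (3S,4S)-5-bromo-3-(3,5-dimethoxyphenyl)-7-methoxy-4-(4-methoxyphenyl)chroman-2-one (trans-lactone), via mixed pivalic anhydride 8 (not isolated), via ortho-quinone methide 9 (not isolated), via cis-lactone 10 (not isolated)
Conditions: 7 (1.5 equiv), t-BuCOCl, i-Pr2NEt, CH2Cl2, 0 °C; then (2S,3R)-HyperBTM (10 mol%), 6, i-Pr2NEt, −20 °C to rt; then DBU (0.2 equiv), rt
Reagents that add atoms: none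
Why: This is a chiral isothiourea (Lewis base) catalysed Michael addition–lactonisation, a formal [4+2] between the C1-ammonium enolate formed from 8 and the ortho-quinone methide 9 released from 6 by E1cB loss of sulfinate: the catalyst blocks one enolate face, the closed transition state relays that choice to the benzhydryl carbon so that C4 (the later indane C1) is set as S, the phenoxide then acylates to turn the catalyst over, and DBU finally epimerises the acidic α-aryl C3 to the more stable trans (3S) arrangement.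

Step 5
Reactants: 11 (3S,4S)-5-bromo-3-(3,5-dimethoxyphenyl)-7-methoxy-4-(4-methoxyphenyl)chroman-2-one
Product: 12 (2S,3S)-3-(2-bromo-6-hydroxy-4-methoxyphenyl)-2-(3,5-dimethoxyphenyl)-3-(4-methoxyphenyl)propan-1-ol
Conditions: LiBH4 (2.5 equiv), THF, 0 °C to rt
Reagents that add atoms: none
Why: Borohydride reduction of the activated aryl ester opens the lactone to the primary alcohol and the phenol without touching the aryl bromide, and the trans relationship of step 4 is carried over unchanged as the anti arrangement of the open chain.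

Step 6
Reactants: 12 (2S,3S)-3-(2-bromo-6-hydroxy-4-methoxyphenyl)-2-(3,5-dimethoxyphenyl)-3-(4-methoxyphenyl)propan-1-ol
Product: 13 (2S,3S)-3-(2-bromo-4,6-dimethoxyphenyl)-2-(3,5-dimethoxyphenyl)-3-(4-methoxyphenyl)propan-1-ol
Conditions: MeI (1.5 equiv), K2CO3, acetone, 50 °C
Reagents that add atoms: iodomethane, CI
Why: In this Williamson etherification carbonate deprotonates only the phenol, so methylation should occur at the ring A oxygen and not at the primary alcohol.

Step 7
Reactants: 13 (2S,3S)-3-(2-bromo-4,6-dimethoxyphenyl)-2-(3,5-dimethoxyphenyl)-3-(4-methoxyphenyl)propan-1-ol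
Product: 14 (2S,3S)-3-(2-bromo-4,6-dimethoxyphenyl)-2-(3,5-dimethoxyphenyl)-3-(4-methoxyphenyl)propanal
Conditions: Dess–Martin periodinane (1.3 equiv), NaHCO3, CH2Cl2, 0 °C; crude product used at once
Reagents that add atoms: none
Why: The Dess–Martin oxidation stops at the aldehyde and runs under buffered, non-basic conditions, which should keep the epimerisable α-aryl centre intact provided the crude aldehyde is used immediately.

Step 8
Reactants: 14 (2S,3S)-3-(2-bromo-4,6-dimethoxyphenyl)-2-(3,5-dimethoxyphenyl)-3-(4-methoxyphenyl)propanal; 15 iodoform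
Product: 16 (1E,3R,4S)-4-(2-bromo-4,6-dimethoxyphenyl)-3-(3,5-dimethoxyphenyl)-1-iodo-4-(4-methoxyphenyl)but-1-ene
Conditions: CrCl2 (6 equiv), 15 (2 equiv), THF/1,4-dioxane, 0 °C to rt
Reagents that add atoms: none
Why: In the Takai olefination the geminal dichromium species formed from iodoform and CrCl2 adds to the aldehyde and eliminates to the E-iodoalkene under conditions that are neither basic enough to epimerise the α-centre nor able to touch the aryl bromide (the descriptor at C3 changes to R only because iodine alters the priorities).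

Step 9
Reactants: 17 5-bromosalicylaldehyde; 18 4-methoxybenzyl chloride
Product: 19 5-bromo-2-[(4-methoxyphenyl)methoxy]benzaldehyde
Conditions: K2CO3, KI (cat.), DMF, 50 °C
Reagents that add atoms: none
Why: Williamson etherification of the phenoxide with the reactive benzylic chloride installs the 4-methoxybenzyl group whose CH2 later becomes C2 of the dihydrobenzofuran.

Step 10
Reactants: 19 5-bromo-2-[(4-methoxyphenyl)methoxy]benzaldehyde; 20 1-bromo-3,5-dimethoxybenzene
Product: 22 racemic {5-bromo-2-[(4-methoxyphenyl)methoxy]phenyl}(3,5-dimethoxyphenyl)methanol, via 3,5-dimethoxyphenylmagnesium bromide 21 (not isolated)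
Conditions: 20, Mg, THF, reflux; then 19, THF, −20 °C to 0 °C; sat. NH4Cl
Reagents that add atoms: none
Why: Grignard addition to the aldehyde is much faster than halogen–magnesium exchange at the aryl bromide at low temperature, so the diaryl carbinol should form cleanly (racemic, the centre is oxidised next).

Step 11
Reactants: 22 racemic {5-bromo-2-[(4-methoxyphenyl)methoxy]phenyl}(3,5-dimethoxyphenyl)methanol
Product: 23 {5-bromo-2-[(4-methoxyphenyl)methoxy]phenyl}(3,5-dimethoxyphenyl)methanone
Conditions: activated MnO2 (15 equiv), CH2Cl2, rt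
Reagents that add atoms: none
Why: Oxidation of the doubly benzylic alcohol with activated MnO2 gives the benzophenone without affecting the 4-methoxybenzyl ether.

Step 12
Reactants: 23 {5-bromo-2-[(4-methoxyphenyl)methoxy]phenyl}(3,5-dimethoxyphenyl)methanone
Product: 24 hydrazone of 23 (E/Z mixture)
Conditions: N2H4·H2O (10 equiv), AcOH (cat.), EtOH, 80 °C
Reagents that add atoms: hydrazine, NN
Why: Acid-catalysed condensation of the hindered diaryl ketone with a large excess of hydrazine gives the free hydrazone and suppresses azine formation.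

Step 13
Reactants: 24 hydrazone of 23
Product: 26 (2S,3R)-5-bromo-3-(3,5-dimethoxyphenyl)-2-(4-methoxyphenyl)-2,3-dihydro-1-benzofuran (cis), via diaryldiazomethane 25 (not isolated)
Conditions: MnO2 (8 equiv), CH2Cl2, 0 °C, filtration through Celite; filtrate added to Rh2(R-PTAD)4 (1 mol%), CH2Cl2, 0 °C to rt
Reagents that add atoms: none
Why: MnO2 dehydrogenates the hydrazone to the donor/donor diazo compound 25, whose dirhodium carbene undergoes a concerted 1,5 C–H insertion into the ether CH2 activated by oxygen and the 4-methoxyphenyl ring (intramolecular carbene C–H insertion closing the five-membered ring), the chiral carboxylate ligands fixing C3 as R and the compact transition state placing the two aryl groups cis (C2 S).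

Step 14
Reactants: 26 (2S,3R)-5-bromo-3-(3,5-dimethoxyphenyl)-2-(4-methoxyphenyl)-2,3-dihydro-1-benzofuran
Product: 27 (2R,3R)-5-bromo-3-(3,5-dimethoxyphenyl)-2-(4-methoxyphenyl)-2,3-dihydro-1-benzofuran (trans)
Conditions: CF3CO2H (5 equiv), CH2Cl2 (dilute), 0 °C to rt
Reagents that add atoms: none
Why: In this acid-mediated epimerisation, protonation of O1 reversibly ionises the C2–O bond to a 4-methoxybenzylic cation that stays tethered to the phenol and re-closes to the thermodynamically preferred trans isomer, so C2 is inverted to R while C3, which is not involved, keeps its configuration.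

Step 15
Reactants: 27 (2R,3R)-5-bromo-3-(3,5-dimethoxyphenyl)-2-(4-methoxyphenyl)-2,3-dihydro-1-benzofuran
Product: 28 2-[(2R,3R)-3-(3,5-dimethoxyphenyl)-2-(4-methoxyphenyl)-2,3-dihydro-1-benzofuran-5-yl]-4,4,5,5-tetramethyl-1,3,2-dioxaborolane
Conditions: B2pin2 (1.3 equiv), Pd(dppf)Cl2 (5 mol%), KOAc, 1,4-dioxane, 85 °C
Reagents that add atoms: bis(pinacolato)diboron, CC1(C)OB(OC1(C)C)B1OC(C)(C)C(C)(C)O1
Why: Miyaura borylation of the aryl bromide under weakly basic KOAc conditions leaves the trans-dihydrobenzofuran and its stereocentres untouched.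

Step 16
Reactants: 16 (1E,3R,4S)-4-(2-bromo-4,6-dimethoxyphenyl)-3-(3,5-dimethoxyphenyl)-1-iodo-4-(4-methoxyphenyl)but-1-ene; 28 2-[(2R,3R)-3-(3,5-dimethoxyphenyl)-2-(4-methoxyphenyl)-2,3-dihydro-1-benzofuran-5-yl]-4,4,5,5-tetramethyl-1,3,2-dioxaborolane
Product: 29 (2R,3R)-5-[(1E,3S,4S)-4-(2-bromo-4,6-dimethoxyphenyl)-3-(3,5-dimethoxyphenyl)-4-(4-methoxyphenyl)but-1-en-1-yl]-3-(3,5-dimethoxyphenyl)-2-(4-methoxyphenyl)-2,3-dihydro-1-benzofuran
Conditions: Pd(PPh3)4 (5 mol%), K3PO4 (2 M aq.), THF, 45 °C
Reagents that add atoms: none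
Why: In this Suzuki–Miyaura coupling, oxidative addition of zerovalent palladium into the alkenyl C–I bond is far faster than into the hindered, electron-rich ring A C–Br bond at this temperature, and the coupling proceeds with retention of the E geometry and without touching any stereocentre.

Step 17
Reactants: 29 (2R,3R)-5-[(1E,3S,4S)-4-(2-bromo-4,6-dimethoxyphenyl)-3-(3,5-dimethoxyphenyl)-4-(4-methoxyphenyl)but-1-en-1-yl]-3-(3,5-dimethoxyphenyl)-2-(4-methoxyphenyl)-2,3-dihydro-1-benzofuran
Product: 30 (2R,3R)-5-{(E)-[(1S,2S)-2-(3,5-dimethoxyphenyl)-5,7-dimethoxy-1-(4-methoxyphenyl)indan-3-ylidene]methyl}-3-(3,5-dimethoxyphenyl)-2-(4-methoxyphenyl)-2,3-dihydro-1-benzofuran (octa-O-methyl ether of the target)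
Conditions: Pd(OAc)2 (10 mol%), P(o-tol)3 (25 mol%), Ag2CO3 (1.5 equiv), DMF, 90 °C
Reagents that add atoms: none
Why: Zerovalent palladium inserts into the ring A C–Br bond (only one ortho position is substituted), the arylpalladium adds syn across the E-styrene so that ring A bonds to C3 and palladium sits on the benzylic CH, and after rotation about the C3–CH bond syn-β-hydride elimination of the only β-hydrogen (on C3) releases the exocyclic alkene, Ag2CO3 taking up the HBr. The closest known reaction type is the intramolecular Mizoroki–Heck cyclisation of an aryl halide onto a 1,2-disubstituted styrene to give a benzylidene-indane. The five-membered carbocycle closes in the 5-exo-trig mode. No new stereocentre is made: the E geometry (ring A trans to the dihydrobenzofuran aryl) is dictated by syn addition followed by syn elimination on the E-alkene supplied by steps 8 and 16, and C1 and C2 are bystanders because no strong base is present. The step needs 5-exo rather than 6-endo insertion or C–H arylation of the C1 aryl, and no alkene migration into the ring; the three-atom tether and the benzylic stabilisation of the alkylpalladium favour 5-exo, and bromide abstraction by silver keeps palladium cationic and removes the hydridopalladium species quickly, which should suppress re-addition towards the indene.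

Step 18
Reactants: 30 octa-O-methyl ether of the target
Product: 31 CNP0184753.1, (1S,2S,3E)-3-{[(2R,3R)-3-(3,5-dihydroxyphenyl)-2-(4-hydroxyphenyl)-2,3-dihydro-1-benzofuran-5-yl]methylidene}-2-(3,5-dihydroxyphenyl)-1-(4-hydroxyphenyl)indane-5,7-diol
Conditions: BCl3 (16 equiv), n-Bu4NI (16 equiv), CH2Cl2, −78 °C to rt; MeOH/H2O quench
Reagents that add atoms: none
Why: Iodide-assisted boron trihalide ether cleavage (SN2 attack of iodide on the boron-complexed methyl ethers) should remove all eight methyl groups at or below room temperature; if the dihydrobenzofuran C2–O bond ionises under these conditions it re-closes to the same, thermodynamically preferred trans isomer, and the low temperature limits protonation of the exocyclic alkene.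

Compound list
1 | 2-bromo-4,6-dimethoxybenzaldehyde | COc1cc(Br)c(C=O)c(OC)c1 | starting material
2 | 2-bromo-6-hydroxy-4-methoxybenzaldehyde | COc1cc(O)c(C=O)c(Br)c1 | intermediate
3 | 4-bromoanisole | COc1ccc(Br)cc1 | starting material
4 | 4-methoxyphenylmagnesium bromide | COc1ccc([Mg]Br)cc1 | intermediate
5 | racemic (2-bromo-6-hydroxy-4-methoxyphenyl)(4-methoxyphenyl)methanol | COc1ccc(C(O)c2c(O)cc(OC)cc2Br)cc1 | intermediate
6 | racemic 3-bromo-5-methoxy-2-[(4-methoxyphenyl)(4-methylbenzenesulfonyl)methyl]phenol | COc1ccc(C(c2c(O)cc(OC)cc2Br)S(=O)(=O)c2ccc(C)cc2)cc1 | intermediate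
7 | 3,5-dimethoxyphenylacetic acid | COc1cc(CC(=O)O)cc(OC)c1 | starting material
8 | 3,5-dimethoxyphenylacetic pivalic anhydride | COc1cc(CC(=O)OC(=O)C(C)(C)C)cc(OC)c1 | intermediate
9 | 5-bromo-3-methoxy-6-[(4-methoxyphenyl)methylidene]cyclohexa-2,4-dien-1-one (ortho-quinone methide) | O=C1C=C(OC)C=C(Br)C1=Cc1ccc(OC)cc1 | intermediate
10 | (3R,4S)-5-bromo-3-(3,5-dimethoxyphenyl)-7-methoxy-4-(4-methoxyphenyl)chroman-2-one (cis-lactone) | O=C1Oc2cc(OC)cc(Br)c2[C@H](c2ccc(OC)cc2)[C@@H]1c1cc(OC)cc(OC)c1 | intermediate
11 | (3S,4S)-5-bromo-3-(3,5-dimethoxyphenyl)-7-methoxy-4-(4-methoxyphenyl)chroman-2-one (trans-lactone) | O=C1Oc2cc(OC)cc(Br)c2[C@H](c2ccc(OC)cc2)[C@H]1c1cc(OC)cc(OC)c1 | intermediate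
12 | (2S,3S)-3-(2-bromo-6-hydroxy-4-methoxyphenyl)-2-(3,5-dimethoxyphenyl)-3-(4-methoxyphenyl)propan-1-ol | OC[C@H](c1cc(OC)cc(OC)c1)[C@@H](c1ccc(OC)cc1)c1c(Br)cc(OC)cc1O | intermediate
13 | (2S,3S)-3-(2-bromo-4,6-dimethoxyphenyl)-2-(3,5-dimethoxyphenyl)-3-(4-methoxyphenyl)propan-1-ol | OC[C@H](c1cc(OC)cc(OC)c1)[C@@H](c1ccc(OC)cc1)c1c(Br)cc(OC)cc1OC | intermediate
14 | (2S,3S)-3-(2-bromo-4,6-dimethoxyphenyl)-2-(3,5-dimethoxyphenyl)-3-(4-methoxyphenyl)propanal | O=C[C@H](c1cc(OC)cc(OC)c1)[C@@H](c1ccc(OC)cc1)c1c(Br)cc(OC)cc1OC | intermediate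
15 | iodoform | IC(I)I | starting material
16 | (1E,3R,4S)-4-(2-bromo-4,6-dimethoxyphenyl)-3-(3,5-dimethoxyphenyl)-1-iodo-4-(4-methoxyphenyl)but-1-ene | I/C=C/[C@H](c1cc(OC)cc(OC)c1)[C@@H](c1ccc(OC)cc1)c1c(Br)cc(OC)cc1OC | intermediate
17 | 5-bromosalicylaldehyde | O=Cc1cc(Br)ccc1O | starting material
18 | 4-methoxybenzyl chloride | COc1ccc(CCl)cc1 | starting material
19 | 5-bromo-2-[(4-methoxyphenyl)methoxy]benzaldehyde | COc1ccc(COc2ccc(Br)cc2C=O)cc1 | intermediate
20 | 1-bromo-3,5-dimethoxybenzene | COc1cc(Br)cc(OC)c1 | starting material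
21 | 3,5-dimethoxyphenylmagnesium bromide | COc1cc([Mg]Br)cc(OC)c1 | intermediate
22 | racemic {5-bromo-2-[(4-methoxyphenyl)methoxy]phenyl}(3,5-dimethoxyphenyl)methanol | COc1ccc(COc2ccc(Br)cc2C(O)c2cc(OC)cc(OC)c2)cc1 | intermediate
23 | {5-bromo-2-[(4-methoxyphenyl)methoxy]phenyl}(3,5-dimethoxyphenyl)methanone | COc1ccc(COc2ccc(Br)cc2C(=O)c2cc(OC)cc(OC)c2)cc1 | intermediate
24 | hydrazone of 23 (E/Z mixture) | COc1ccc(COc2ccc(Br)cc2C(=NN)c2cc(OC)cc(OC)c2)cc1 | intermediate
25 | 4-bromo-2-[diazo(3,5-dimethoxyphenyl)methyl]-1-[(4-methoxyphenyl)methoxy]benzene | COc1ccc(COc2ccc(Br)cc2C(=[N+]=[N-])c2cc(OC)cc(OC)c2)cc1 | intermediate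
26 | (2S,3R)-5-bromo-3-(3,5-dimethoxyphenyl)-2-(4-methoxyphenyl)-2,3-dihydro-1-benzofuran (cis) | Brc1ccc2c(c1)[C@@H](c1cc(OC)cc(OC)c1)[C@@H](c1ccc(OC)cc1)O2 | intermediate
27 | (2R,3R)-5-bromo-3-(3,5-dimethoxyphenyl)-2-(4-methoxyphenyl)-2,3-dihydro-1-benzofuran (trans) | Brc1ccc2c(c1)[C@@H](c1cc(OC)cc(OC)c1)[C@H](c1ccc(OC)cc1)O2 | intermediate
28 | 2-[(2R,3R)-3-(3,5-dimethoxyphenyl)-2-(4-methoxyphenyl)-2,3-dihydro-1-benzofuran-5-yl]-4,4,5,5-tetramethyl-1,3,2-dioxaborolane | CC1(C)OB(OC1(C)C)c1ccc2c(c1)[C@@H](c1cc(OC)cc(OC)c1)[C@H](c1ccc(OC)cc1)O2 | intermediate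
29 | (2R,3R)-5-[(1E,3S,4S)-4-(2-bromo-4,6-dimethoxyphenyl)-3-(3,5-dimethoxyphenyl)-4-(4-methoxyphenyl)but-1-en-1-yl]-3-(3,5-dimethoxyphenyl)-2-(4-methoxyphenyl)-2,3-dihydro-1-benzofuran | COc1ccc([C@@H](c2c(Br)cc(OC)cc2OC)[C@H](/C=C/c2ccc3c(c2)[C@@H](c2cc(OC)cc(OC)c2)[C@H](c2ccc(OC)cc2)O3)c2cc(OC)cc(OC)c2)cc1 | intermediate
30 | (2R,3R)-5-{(E)-[(1S,2S)-2-(3,5-dimethoxyphenyl)-5,7-dimethoxy-1-(4-methoxyphenyl)indan-3-ylidene]methyl}-3-(3,5-dimethoxyphenyl)-2-(4-methoxyphenyl)-2,3-dihydro-1-benzofuran (octa-O-methyl ether of the target) | COc1ccc([C@H]2c3c(OC)cc(OC)cc3/C(=C/c3ccc4c(c3)[C@@H](c3cc(OC)cc(OC)c3)[C@H](c3ccc(OC)cc3)O4)[C@@H]2c2cc(OC)cc(OC)c2)cc1 | intermediate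
31 | CNP0184753.1, (1S,2S,3E)-3-{[(2R,3R)-3-(3,5-dihydroxyphenyl)-2-(4-hydroxyphenyl)-2,3-dihydro-1-benzofuran-5-yl]methylidene}-2-(3,5-dihydroxyphenyl)-1-(4-hydroxyphenyl)indane-5,7-diol | Oc1ccc([C@H]2c3c(O)cc(O)cc3/C(=C/c3ccc4c(c3)[C@@H](c3cc(O)cc(O)c3)[C@H](c3ccc(O)cc3)O4)[C@@H]2c2cc(O)cc(O)c2)cc1 | target

Total step count: 18.
Longest linear sequence: 11 steps (steps 1–8, then 16, 17 and 18); the dihydrobenzofuran branch (steps 9–15) joins at step 16.

Steps most likely to fail

Step 4. The peri bromine twists the ortho-quinone methide out of plane, so the isothiourea may discriminate its faces poorly and the lactone may be obtained with insufficient enantiomeric purity. In that case the same addition–lactonisation would be run from 6 and 7 with an achiral Lewis base (DHPB, 3,4-dihydro-2H-pyrimido[2,1-b]benzothiazole) and the same DBU equilibration. This should give the racemic trans-lactone, that is 11 together with its mirror image, the (3R,4R)-lactone F1. Preparative chromatography on a chiral stationary phase (amylose carbamate phase, supercritical CO2/MeOH) would then separate the two, and the route resumes at 11.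

Step 17. Oxidative addition into the electron-rich, ortho-substituted C–Br bond may be slow at a temperature that the product tolerates, so that protodebromination or hydridopalladium-mediated migration of the alkene into the ring takes over. The fallback changes the substrate rather than the catalyst: 29 would be converted by copper-catalysed aromatic Finkelstein exchange (CuI, NaI, trans-N,N'-dimethylcyclohexane-1,2-diamine, 1,4-dioxane, 110 °C) into the iodo analogue of the Heck precursor F2. Its far faster oxidative addition allows a silver-promoted cationic Mizoroki–Heck closure at about 60 °C (Pd(OAc)2, PPh3, Ag2CO3, MeCN), and the route resumes at 30.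

Step 14. With the phenols still methylated, the benzylic cation may lose the C3 proton (eroding the C3 configuration through a triarylethene) or alkylate another molecule before it re-closes, or the equilibration may stall. The separate epimerisation would then be dropped and the cis series carried forward from 26. Miyaura borylation as in step 15 should give the cis-boronate F3, Suzuki coupling with 16 as in step 16 the cis-configured Heck precursor F4, and the Heck closure of step 17 the C2-epimeric octa-O-methyl ether F5. The BCl3/n-Bu4NI treatment of step 18 then frees the 4-hydroxyphenyl group, which makes reversible C2–O ionisation (para-quinone methide type) easy, so that demethylation and cis-to-trans equilibration occur together and the route is rejoined at 31.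

Further compounds
F1 | step 4 | (3R,4R)-5-bromo-3-(3,5-dimethoxyphenyl)-7-methoxy-4-(4-methoxyphenyl)chroman-2-one (enantiomer of 11) | O=C1Oc2cc(OC)cc(Br)c2[C@@H](c2ccc(OC)cc2)[C@@H]1c1cc(OC)cc(OC)c1
F2 | step 17 | (2R,3R)-5-[(1E,3S,4S)-3-(3,5-dimethoxyphenyl)-4-(2-iodo-4,6-dimethoxyphenyl)-4-(4-methoxyphenyl)but-1-en-1-yl]-3-(3,5-dimethoxyphenyl)-2-(4-methoxyphenyl)-2,3-dihydro-1-benzofuran | COc1ccc([C@@H](c2c(I)cc(OC)cc2OC)[C@H](/C=C/c2ccc3c(c2)[C@@H](c2cc(OC)cc(OC)c2)[C@H](c2ccc(OC)cc2)O3)c2cc(OC)cc(OC)c2)cc1
F3 | step 14 | 2-[(2S,3R)-3-(3,5-dimethoxyphenyl)-2-(4-methoxyphenyl)-2,3-dihydro-1-benzofuran-5-yl]-4,4,5,5-tetramethyl-1,3,2-dioxaborolane (cis) | CC1(C)OB(OC1(C)C)c1ccc2c(c1)[C@@H](c1cc(OC)cc(OC)c1)[C@@H](c1ccc(OC)cc1)O2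
F4 | step 14 | (2S,3R)-5-[(1E,3S,4S)-4-(2-bromo-4,6-dimethoxyphenyl)-3-(3,5-dimethoxyphenyl)-4-(4-methoxyphenyl)but-1-en-1-yl]-3-(3,5-dimethoxyphenyl)-2-(4-methoxyphenyl)-2,3-dihydro-1-benzofuran | COc1ccc([C@@H](c2c(Br)cc(OC)cc2OC)[C@H](/C=C/c2ccc3c(c2)[C@@H](c2cc(OC)cc(OC)c2)[C@@H](c2ccc(OC)cc2)O3)c2cc(OC)cc(OC)c2)cc1
F5 | step 14 | (2S,3R)-5-{(E)-[(1S,2S)-2-(3,5-dimethoxyphenyl)-5,7-dimethoxy-1-(4-methoxyphenyl)indan-3-ylidene]methyl}-3-(3,5-dimethoxyphenyl)-2-(4-methoxyphenyl)-2,3-dihydro-1-benzofuran | COc1ccc([C@H]2c3c(OC)cc(OC)cc3/C(=C/c3ccc4c(c3)[C@@H](c3cc(OC)cc(OC)c3)[C@@H](c3ccc(OC)cc3)O4)[C@@H]2c2cc(OC)cc(OC)c2)cc1
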